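At late times the north run stopped gaining: at 4.00 d intermediate B read 10.0 % and target 3.6 %, a sum no higher than the 13.8 % at 3.00 d. I called the sum at 4.00 d the through-share S, 13.6 %: the part of the charge seen to have reached B or target. The flask asked about is the north run itself.

- north: starting material 0.12 M; protic impurity 0.12 M; the very flask that is asked about, followed so far
- flask: starting material 0.12 M; protic impurity 0.120 M; time 8.0 d

- north (time / d: intermediate B / %, target / %): 0.625: 5.5, 1.2; 0.833: 6.4, 1.7; 1.25: 8.0, 1.7; 1.67: 10.6, 2.2; 2.00: 10.9, 1.9; 3.00: 10.7, 3.1; 4.00: 10.0, 3.6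

(readings scatter by 0.5 percentage points)

- a reading or a percentage of target counts all its forms, free or not

- the best time, 8.0 d at the latest, for intermediate B
- the amount of intermediate B, in percent of the starting material charged, at that time

I reckoned B at the peak of this flask two ways, from different readings. B read 10.9 % at 2.00 d and 10.7 % at 3.00 d, so I put the peak near 2.50 d, at their mean of 10.8 %. Alternatively, if S already stood by then, B was S less the target present. A straight line through the first and last target readings gives 2.53 % there, so B was 11.1 %. The two differ by 0.27 percentage points, less than the scatter of 0.5 points, so I trusted both. If the protic impurity took the rest of the charge, the partition ratio, lost against through, was 6.35.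

The forecast gave 2.5 d (1.8 d to 3.4 d) and 10.8 % (10.2 % to 11.4 %), holding that “formation of B essentially stops early”.

The flask gave 2.56 d and 11.1 %.

    starting material ⇌ intermediate A (K = 0.770, k = 1.00 × 10⁻⁵ s⁻¹)
    intermediate A ⇌ intermediate B (K = 2.40, k = 9.30 × 10⁻⁶ s⁻¹)
    starting material ⇌ intermediate C (K = 0.630, k = 9.50 × 10⁻⁷ s⁻¹)
    intermediate A → side product (k = 1.30 × 10⁻⁶ s⁻¹)
    intermediate C → target (k = 1.10 × 10⁻⁵ s⁻¹)
    starting material + protic impurity → quenched substrate (k = 2.60 × 10⁻⁴ M⁻¹ s⁻¹)
    crystals ⇌ target, rate k7*(cs7 - [target]) while solid is left; crystals form when [target] > cs7 (solubility = 0.0760 M, k = 3.50 × 10⁻⁴ s⁻¹)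

In this flask, quenched substrate stood at 59.6 % by 0.800 d, with 73 % of that step's turnover up to 8.0 d behind it. At 2.56 d, with starting material at 4.58 %, B and target summed to 14.0 %. Scaling the ratio by the impurity charge and keeping B's part of S, I reckoned 7.03 % for the flask with 0.20 M of protic impurity; that flask peaked at 6.47 %.

The numbers in the tables stem from a simulated flask for an exercise.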